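**Retrosynthetic overview**

The route rests on the tertiary α-ketol in the ring of target 14: the C6 ketone next to the quaternary carbinol C1 (OH, C7H2OBz), with C1 also bonded to C2 (CH–OAc).
Disconnection 1 (key): undo the C1–C2 bond and re-bond C2 to C6, which gives acylcyclopentenol 13, a cyclopentene whose carbinol carbon (future C6) carries the benzoyloxyacetyl group (future C1 and C7).
Disconnection 2: the esters of 13 go back to masked hydroxyls; C2–OH is freed from TMS and acetylated first, the ketone and C7–OH come from a 1-ethoxyvinyl group by OsO4, C3–OH is freed from TBS, and both benzoates go on last.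
Disconnection 3: the carbinol C–C bond comes from 1-ethoxyvinyllithium and the trans-4,5-bis(silyloxy)cyclopentenone 4, which comes from α′-hydroxylation of enone 1.
Ring order: the five-membered ring is bought with 1; the six-membered ring is formed last, by ring expansion.

Key step: step 8

Assumption: enone 1 is bought as the single (S)-enantiomer. Cyclopentene intermediates are numbered C1 (carbonyl, later carbinol), C2=C3, C4 (silyloxy carbon of 1), C5 (α′ carbon); these become C6, C5=C4, C3 and C2 of the target, and the side-chain carbons become C1 and C7.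

**Route**

Step 1
Reactants: 1 (S)-4-(tert-butyldimethylsilyloxy)cyclopent-2-en-1-one
Product: 3 (4R,5S)-4-(tert-butyldimethylsilyloxy)-5-hydroxycyclopent-2-en-1-one, via lithium dienolate 2 (not isolated)
Conditions: LDA, THF, −78 °C; 3-phenyl-2-(phenylsulfonyl)oxaziridine, −78 °C; AcOH quench
Reagents that add atoms: 3-phenyl-2-(phenylsulfonyl)oxaziridine, O=S(=O)(c1ccccc1)N1OC1c1ccccc1
Why: Kinetic α′-deprotonation gives the cross-conjugated lithium dienolate, which the N-sulfonyloxaziridine hydroxylates (Davis enolate oxidation) on the face anti to the C4 silyloxy group, so the new C5 carbinol should be set trans to C4–O, while the low temperature holds back siloxide β-elimination and deprotonation at C4.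

Step 2
Reactants: 3 (4R,5S)-4-(tert-butyldimethylsilyloxy)-5-hydroxycyclopent-2-en-1-one
Product: 4 (4R,5S)-4-(tert-butyldimethylsilyloxy)-5-(trimethylsilyloxy)cyclopent-2-en-1-one
Conditions: N-(trimethylsilyl)imidazole, CH2Cl2, 0 °C → rt
Reagents that add atoms: N-(trimethylsilyl)imidazole, C[Si](C)(C)n1ccnc1
Why: Silylation of the secondary α′-hydroxyl with a silylimidazole is fast under neutral conditions and masks the acidic OH for the organolithium step without disturbing the base-sensitive β-silyloxy enone; no stereocenter is formed.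

Step 3
Reactants: 4 (4R,5S)-4-(tert-butyldimethylsilyloxy)-5-(trimethylsilyloxy)cyclopent-2-en-1-one; 5 ethyl vinyl ether
Product: 8 (1R,4R,5S)-4-(tert-butyldimethylsilyloxy)-1-(1-ethoxyethenyl)cyclopent-2-ene-1,5-diol, via 1-ethoxyvinyllithium 6 (not isolated), via lithium alkoxide adduct 7 (not isolated)
Conditions: 5 (excess), t-BuLi, THF, −78 → 0 °C; add 4, −78 °C; then MeOH, K2CO3 (cat.), 0 °C
Reagents that add atoms: none
Why: α-Lithiated ethyl vinyl ether is an acyl-anion equivalent that should add 1,2 to the enone carbonyl (organolithium carbonyl addition) anti to the adjacent C5–O bond (Felkin–Anh torsional and polar control by the α-substituent), which sets the C1 carbinol with OH cis to C5–O, and base methanolysis then removes only the TMS group, on whichever oxygen it sits after any 1,4-silyl shift.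

Step 4
Reactants: 8 (1R,4R,5S)-4-(tert-butyldimethylsilyloxy)-1-(1-ethoxyethenyl)cyclopent-2-ene-1,5-diol
Product: 9 (1S,2R,5R)-5-(tert-butyldimethylsilyloxy)-2-(1-ethoxyethenyl)-2-hydroxycyclopent-3-en-1-yl acetate
Conditions: Ac2O, pyridine, DMAP (cat.), CH2Cl2, 0 °C; NaHCO3 work-up
Reagents that add atoms: acetic anhydride, CC(=O)OC(C)=O
Why: DMAP-catalysed acylation distinguishes the secondary C5 hydroxyl from the tertiary C1 hydroxyl on steric grounds, and the basic medium preserves the acid-labile enol ether; no stereocenter changes.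

Step 5
Reactants: 9 (1S,2R,5R)-5-(tert-butyldimethylsilyloxy)-2-(1-ethoxyethenyl)-2-hydroxycyclopent-3-en-1-yl acetate
Product: 11 (1S,2R,5R)-5-(tert-butyldimethylsilyloxy)-2-hydroxy-2-(hydroxyacetyl)cyclopent-3-en-1-yl acetate, via ethyl hemiketal 10 (not isolated)
Conditions: OsO4 (2 mol %), NMO (1.1 equiv), acetone–H2O, 0 °C
Reagents that add atoms: N-methylmorpholine N-oxide, C[N+]1([O-])CCOCC1; water, O
Why: Catalytic dihydroxylation (Upjohn conditions) should take the electron-rich enol ether far faster than the ring alkene, which is deactivated by two allylic C–O bonds, and the hemiketal collapses to the hydroxymethyl ketone with loss of ethanol; the only new stereocenter is the transient hemiketal carbon, which disappears.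

Step 6
Reactants: 11 (1S,2R,5R)-5-(tert-butyldimethylsilyloxy)-2-hydroxy-2-(hydroxyacetyl)cyclopent-3-en-1-yl acetate
Product: 12 (1S,2R,5R)-2,5-dihydroxy-2-(hydroxyacetyl)cyclopent-3-en-1-yl acetate
Conditions: HF·pyridine, pyridine, THF, 0 °C → rt
Reagents that add atoms: none
Why: Buffered acidic fluoride desilylation frees the allylic hydroxyl without the alkoxide intermediates that would invite acetyl migration or ketol isomerisation; no stereocenter changes.

Step 7
Reactants: 12 (1S,2R,5R)-2,5-dihydroxy-2-(hydroxyacetyl)cyclopent-3-en-1-yl acetate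
Product: 13 2-[(1R,4R,5S)-5-acetoxy-4-(benzoyloxy)-1-hydroxycyclopent-2-en-1-yl]-2-oxoethyl benzoate
Conditions: BzCl (2.4 equiv), pyridine, CH2Cl2, 0 °C
Reagents that add atoms: benzoyl chloride, O=C(Cl)c1ccccc1
Why: Acylation with an acid chloride in pyridine should esterify the primary ketol hydroxyl and the secondary allylic hydroxyl while the hindered tertiary hydroxyl stays free, as in step 4; no stereocenter changes.

Step 8
Reactants: 13 2-[(1R,4R,5S)-5-acetoxy-4-(benzoyloxy)-1-hydroxycyclopent-2-en-1-yl]-2-oxoethyl benzoate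
Product: 14 2-O-acetylzeylenone, [(1S,2S,3R)-2-acetoxy-3-(benzoyloxy)-1-hydroxy-6-oxocyclohex-4-en-1-yl]methyl benzoate
Conditions: Sc(OTf)3 (10 mol %), 4 Å MS, ClCH2CH2Cl, 40 → 70 °C
Reagents that add atoms: none
Why: Sc(III) should bind the tertiary hydroxyl and the side-chain carbonyl of 13 in a five-membered chelate that holds the O–C–C=O unit syn-periplanar, and the ring bond from the carbinol carbon to the acetoxy-bearing carbon (target C2) then shifts with retention to the carbonyl carbon while the carbinol collapses to the C6 ketone, an α-ketol (acyloin) rearrangement of the type known as D-homoannulation of 17-hydroxy-20-keto steroids. The six-membered ring is closed by this 1,2-shift itself, a one-carbon ring expansion that inserts the former side-chain carbonyl carbon between C6 and C2, not a cyclisation of a chain. The new stereocenter C1 is controlled by the carbinol configuration of 13 read through the chelated rotamer: C2 attacks the carbonyl face that places the new hydroxyl cis to C2–OAc and C7 trans to it, which is (1S), and C2 and C3 are not touched. The step needs the sp3 carbon C2, not the vinyl carbon, to end up on C1, and this is secured thermodynamically, because 13, 14 and the iso-ketol from vinyl migration form a closed set that interconverts by 1,2-shifts under the same catalysis and 14 alone has the ketone conjugated with C4=C5 in a six-membered ring. The iso-ketol, if it forms first, should reach the same diastereomer 14 by a suprafacial shift of C7, so both channels converge. Ionisation of the allylic benzoate or of the tertiary alcohol is disfavoured because each cation would sit next to a carbonyl-bearing or acyloxy-bearing carbon.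

**Compound list**

1 | (S)-4-(tert-butyldimethylsilyloxy)cyclopent-2-en-1-one | O=C1C=C[C@@H](O[Si](C)(C)C(C)(C)C)C1 | starting material
2 | lithium (R)-3-(tert-butyldimethylsilyloxy)cyclopenta-1,4-dien-1-olate (α′-dienolate of 1) | [Li]OC1=C[C@H](O[Si](C)(C)C(C)(C)C)C=C1 | intermediate
3 | (4R,5S)-4-(tert-butyldimethylsilyloxy)-5-hydroxycyclopent-2-en-1-one | O[C@H]1[C@H](O[Si](C)(C)C(C)(C)C)C=CC1=O | intermediate
4 | (4R,5S)-4-(tert-butyldimethylsilyloxy)-5-(trimethylsilyloxy)cyclopent-2-en-1-one | C[Si](C)(C)O[C@H]1[C@H](O[Si](C)(C)C(C)(C)C)C=CC1=O | intermediate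
5 | ethyl vinyl ether | C=COCC | starting material
6 | 1-ethoxyvinyllithium | [Li]C(=C)OCC | intermediate
7 | lithium (1R,4R,5S)-4-(tert-butyldimethylsilyloxy)-1-(1-ethoxyethenyl)-5-(trimethylsilyloxy)cyclopent-2-en-1-olate | C[Si](C)(C)O[C@H]1[C@H](O[Si](C)(C)C(C)(C)C)C=C[C@]1(O[Li])C(=C)OCC | intermediate
8 | (1R,4R,5S)-4-(tert-butyldimethylsilyloxy)-1-(1-ethoxyethenyl)cyclopent-2-ene-1,5-diol | O[C@H]1[C@H](O[Si](C)(C)C(C)(C)C)C=C[C@]1(O)C(=C)OCC | intermediate
9 | (1S,2R,5R)-5-(tert-butyldimethylsilyloxy)-2-(1-ethoxyethenyl)-2-hydroxycyclopent-3-en-1-yl acetate | CC(=O)O[C@H]1[C@H](O[Si](C)(C)C(C)(C)C)C=C[C@]1(O)C(=C)OCC | intermediate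
10 | (1S,2R,5R)-5-(tert-butyldimethylsilyloxy)-2-(1-ethoxy-1,2-dihydroxyethyl)-2-hydroxycyclopent-3-en-1-yl acetate (ethyl hemiketal, hemiketal carbon undefined) | CC(=O)O[C@H]1[C@H](O[Si](C)(C)C(C)(C)C)C=C[C@]1(O)C(O)(CO)OCC | intermediate
11 | (1S,2R,5R)-5-(tert-butyldimethylsilyloxy)-2-hydroxy-2-(hydroxyacetyl)cyclopent-3-en-1-yl acetate | CC(=O)O[C@H]1[C@H](O[Si](C)(C)C(C)(C)C)C=C[C@]1(O)C(=O)CO | intermediate
12 | (1S,2R,5R)-2,5-dihydroxy-2-(hydroxyacetyl)cyclopent-3-en-1-yl acetate | CC(=O)O[C@H]1[C@H](O)C=C[C@]1(O)C(=O)CO | intermediate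
13 | 2-[(1R,4R,5S)-5-acetoxy-4-(benzoyloxy)-1-hydroxycyclopent-2-en-1-yl]-2-oxoethyl benzoate | CC(=O)O[C@H]1[C@H](OC(=O)c2ccccc2)C=C[C@]1(O)C(=O)COC(=O)c1ccccc1 | intermediate
14 | 2-O-acetylzeylenone, [(1S,2S,3R)-2-acetoxy-3-(benzoyloxy)-1-hydroxy-6-oxocyclohex-4-en-1-yl]methyl benzoate | CC(=O)O[C@H]1[C@H](OC(=O)c2ccccc2)C=CC(=O)[C@]1(O)COC(=O)c1ccccc1 | target

**Totals and risks**

Total step count: 8. Longest linear sequence: 8 steps (1 → 14).

Steps most likely to fail:

Step 8. The vinyl carbon may shift faster than C2 and the iso-ketol may then fail to funnel on, or the Lewis acid may scramble the esters before the conjugated enone is reached. The fallback runs the shift on a ketol whose C2 oxygen is a free carbinol, a better migrating carbon than an acetoxy-bearing one, and adds the acetate last. It sets out from diol 8. OsO4/NMO would give, through the ethyl hemiketal F1, the silyl-protected hydroxymethyl ketone F2. HF·pyridine would then give the tetraol F3. BzCl (2 equiv) with 2,4,6-collidine at low temperature should benzoylate the primary and the less hindered allylic secondary hydroxyl to give the 2-deacetyl ketol dibenzoate F4. The Lewis-acid α-ketol shift of F4 would give zeylenone F5, and Ac2O/pyridine on its secondary C2 hydroxyl returns to the route at 14.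

Step 3. The branched vinyl anion may show poor facial selectivity, because the face it must use also carries the C4 silyloxy group, or it may enolise the ketone. The fallback uses a slim sp nucleophile and a different oxidation of the side chain. It sets out from 4. Ethynylmagnesium bromide (THF, −78 → 0 °C) would give the TMS-protected propargylic alcohol F6, and K2CO3/MeOH the ethynyl diol F7. Ac2O/pyridine/DMAP would give the C5 acetate F8. Gold-catalysed alkyne oxidation (Ph3PAuNTf2, 8-methylquinoline N-oxide, benzoic acid in excess so that O–H insertion outruns closure to a spiro-oxetanone) would give the benzoyloxymethyl ketone F9. HF·pyridine would give the allylic alcohol F10, and BzCl/pyridine returns to the route at 13.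

Step 1. The dienolate may lose siloxide to a cyclopentadienone, C4 may be deprotonated with erosion of enantiopurity, or the enolate may condense with the sulfonimine by-product. The fallback avoids a free enolate. It sets out from 1. Mn(OAc)3 in benzene at reflux (α′-acetoxylation of enones) should give the trans acetoxy enone F11, and lipase-mediated hydrolysis in pH 7 buffer would release the alcohol and return to the route at 3.

**Further compounds**

F1 | step 8 | 1-[(1R,4R,5S)-4-(tert-butyldimethylsilyloxy)-1,5-dihydroxycyclopent-2-en-1-yl]-1-ethoxyethane-1,2-diol (ethyl hemiketal, hemiketal carbon undefined) | O[C@H]1[C@H](O[Si](C)(C)C(C)(C)C)C=C[C@]1(O)C(O)(CO)OCC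
F2 | step 8 | 1-[(1R,4R,5S)-4-(tert-butyldimethylsilyloxy)-1,5-dihydroxycyclopent-2-en-1-yl]-2-hydroxyethan-1-one | O[C@H]1[C@H](O[Si](C)(C)C(C)(C)C)C=C[C@]1(O)C(=O)CO
F3 | step 8 | 2-hydroxy-1-[(1R,4R,5S)-1,4,5-trihydroxycyclopent-2-en-1-yl]ethan-1-one | O[C@H]1[C@H](O)C=C[C@]1(O)C(=O)CO
F4 | step 8 | 2-[(1R,4R,5S)-4-(benzoyloxy)-1,5-dihydroxycyclopent-2-en-1-yl]-2-oxoethyl benzoate | O[C@H]1[C@H](OC(=O)c2ccccc2)C=C[C@]1(O)C(=O)COC(=O)c1ccccc1
F5 | step 8 | zeylenone, [(1S,2S,3R)-3-(benzoyloxy)-1,2-dihydroxy-6-oxocyclohex-4-en-1-yl]methyl benzoate | O[C@H]1[C@H](OC(=O)c2ccccc2)C=CC(=O)[C@]1(O)COC(=O)c1ccccc1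
F6 | step 3 | (1S,4R,5S)-4-(tert-butyldimethylsilyloxy)-1-ethynyl-5-(trimethylsilyloxy)cyclopent-2-en-1-ol | C[Si](C)(C)O[C@H]1[C@H](O[Si](C)(C)C(C)(C)C)C=C[C@]1(O)C#C
F7 | step 3 | (1S,4R,5S)-4-(tert-butyldimethylsilyloxy)-1-ethynylcyclopent-2-ene-1,5-diol | O[C@H]1[C@H](O[Si](C)(C)C(C)(C)C)C=C[C@]1(O)C#C
F8 | step 3 | (1S,2S,5R)-5-(tert-butyldimethylsilyloxy)-2-ethynyl-2-hydroxycyclopent-3-en-1-yl acetate | CC(=O)O[C@H]1[C@H](O[Si](C)(C)C(C)(C)C)C=C[C@]1(O)C#C
F9 | step 3 | 2-[(1R,4R,5S)-5-acetoxy-4-(tert-butyldimethylsilyloxy)-1-hydroxycyclopent-2-en-1-yl]-2-oxoethyl benzoate | CC(=O)O[C@H]1[C@H](O[Si](C)(C)C(C)(C)C)C=C[C@]1(O)C(=O)COC(=O)c1ccccc1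
F10 | step 3 | 2-[(1R,4R,5S)-5-acetoxy-1,4-dihydroxycyclopent-2-en-1-yl]-2-oxoethyl benzoate | CC(=O)O[C@H]1[C@H](O)C=C[C@]1(O)C(=O)COC(=O)c1ccccc1
F11 | step 1 | (1S,5R)-5-(tert-butyldimethylsilyloxy)-2-oxocyclopent-3-en-1-yl acetate | CC(=O)O[C@H]1[C@H](O[Si](C)(C)C(C)(C)C)C=CC1=O
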